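The ten-membered ring is disconnected at C5–C6 (germacrane numbering: C1=C10, C9 ester, C8 lactone oxygen, C7, C6 carbinol, C4–C5 epoxide, lactone C11–C13). The feature exploited is that the C6 carbinol flanking the cis-4,5-epoxide of the carbocycle is a masked (Z)-allylic alcohol. One chromium/nickel-mediated alkenyl iodide–aldehyde cyclization forms C5–C6, closes the carbocycle, sets C6 and keeps the Z-C4=C5 geometry; the new hydroxyl later directs the epoxidation. The precursor is a trans-β,γ-disubstituted γ-butyrolactone with the C6 aldehyde on C7 and, on C8, the C9 isobutyrate chain that ends in the (Z)-C5 iodoalkene. C13 is added after ring closure.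

Key step: step 11

Remark: the cyclization substrate 23 and its product 25 have an unsubstituted C11 methylene, so they are 13-nor lactones and not 11,13-dihydro compounds (which would carry a C11 methyl group); CIP descriptors at C6 and C7 change along the route through priority changes only, no centre is inverted.

Step 1
Reactants: 1 pent-3-yn-1-ol
Product: 2 5-bromopent-2-yne
Conditions: CBr4, PPh3, CH2Cl2, 0 °C → rt
Reagents that add atoms: tetrabromomethane, BrC(Br)(Br)Br
Why: Appel reaction: the alcohol is activated as an alkoxyphosphonium ion and displaced by bromide in an SN2 step, the internal alkyne being inert.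

Step 2
Reactants: 2 5-bromopent-2-yne; 3 propyne
Product: 7 (Z)-1-iodo-2-methylhept-1-en-5-yne, via Grignard reagent 4 (not isolated), via alkylcopper 5 (not isolated), via alkenylcopper 6 (not isolated)
Conditions: Mg, Et2O, rt; CuBr·SMe2, Et2O/SMe2, −45 °C; propyne, −25 °C; I2, THF, −50 → 0 °C
Reagents that add atoms: iodine, II
Why: Alkyne carbocupration: the Grignard reagent is transmetalated to the alkylcopper, which adds syn across propyne with the alkyl group on the internal carbon and copper on the terminal carbon, so that iodinolysis with retention should give the Z iodide (C3 cis to iodine), while the internal alkyne of the chain is not carbometalated.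

Step 3
Reactants: 8 (R)-5-(hydroxymethyl)dihydrofuran-2(3H)-one
Product: 9 (R)-5-[(tert-butyldiphenylsilyloxy)methyl]dihydrofuran-2(3H)-one
Conditions: t-BuPh2SiCl, imidazole, DMF, 0 °C → rt
Reagents that add atoms: tert-butyl(chloro)diphenylsilane, CC(C)(C)[Si](Cl)(c1ccccc1)c1ccccc1
Why: Imidazole-promoted silyl ether formation masks the primary alcohol with a bulky group that later shields one face of the butenolide.

Step 4
Reactants: 9 (R)-5-[(tert-butyldiphenylsilyloxy)methyl]dihydrofuran-2(3H)-one
Product: 13 (R)-5-[(tert-butyldiphenylsilyloxy)methyl]furan-2(5H)-one, via lithium enolate 10 (not isolated), via α-phenylselanyl lactone 11 (not isolated), via selenoxide 12 (not isolated)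
Conditions: LiN(SiMe3)2, THF, −78 °C; PhSeBr, −78 °C; then AcOH, 30% H2O2, 0 °C → rt
Reagents that add atoms: none
Why: Selenoxide elimination: α-selenenylation of the lactone enolate, oxidation to the selenoxide and syn elimination toward the only β-hydrogens (lactone C4) should give the butenolide without touching the C5 stereocentre (the future C8).

Step 5
Reactants: 13 (R)-5-[(tert-butyldiphenylsilyloxy)methyl]furan-2(5H)-one; 14 1,3-dithiane
Product: 16 (4R,5R)-5-[(tert-butyldiphenylsilyloxy)methyl]-4-(1,3-dithian-2-yl)dihydrofuran-2(3H)-one, via 2-lithio-1,3-dithiane 15 (not isolated)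
Conditions: n-BuLi, THF, −30 °C; then 13, −78 °C; AcOH, −78 °C
Reagents that add atoms: none
Why: Conjugate (Michael) addition of the lithiated dithiane to the butenolide: the nucleophile should enter anti to the bulky silyloxymethyl group, which sets C7 (lactone C4, R) trans to C8 and brings in C6 at the aldehyde oxidation level.

Step 6
Reactants: 16 (4R,5R)-5-[(tert-butyldiphenylsilyloxy)methyl]-4-(1,3-dithian-2-yl)dihydrofuran-2(3H)-one
Product: 17 (4R,5R)-4-(1,3-dithian-2-yl)-5-(hydroxymethyl)dihydrofuran-2(3H)-one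
Conditions: HF·pyridine, pyridine, THF, 0 °C → rt
Reagents that add atoms: none
Why: Fluoride-mediated desilylation under buffered, non-basic conditions should free the primary alcohol without opening or rearranging the lactone.

Step 7
Reactants: 17 (4R,5R)-4-(1,3-dithian-2-yl)-5-(hydroxymethyl)dihydrofuran-2(3H)-one
Product: 18 (2R,3R)-3-(1,3-dithian-2-yl)-5-oxotetrahydrofuran-2-carbaldehyde
Conditions: (COCl)2, DMSO, CH2Cl2, −78 °C; i-Pr2NEt, −78 → −30 °C; used crude
Reagents that add atoms: none
Why: Swern oxidation stops at the aldehyde and tolerates the dithiane, and the low temperature and hindered amine should keep the α-oxygenated C8 centre from epimerizing.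

Step 8
Reactants: 7 (Z)-1-iodo-2-methylhept-1-en-5-yne; 18 (2R,3R)-3-(1,3-dithian-2-yl)-5-oxotetrahydrofuran-2-carbaldehyde
Product: 21 (4R,5R)-4-(1,3-dithian-2-yl)-5-[(1S,2E,6Z)-1-hydroxy-7-iodo-2,6-dimethylhepta-2,6-dien-1-yl]dihydrofuran-2(3H)-one, via alkenylzirconocene 19 (not isolated), via alkenylzinc 20 (not isolated)
Conditions: Cp2Zr(H)Cl, CH2Cl2, rt (aged until the regioisomers equilibrate); Me2Zn, toluene, −65 °C; 18, −65 → 0 °C; aq. NH4Cl
Reagents that add atoms: none
Why: Hydrozirconation, transmetalation to zinc and carbonyl addition: syn addition of Zr–H places zirconium on the less hindered, methyl-bearing alkyne carbon and fixes the E geometry of C1=C10, the alkenylzinc adds to the aldehyde only, and C9 (S) should be set by polar Felkin–Anh attack anti to the C8–O bond of the poorly chelating lactone oxygen, giving the 8,9-anti relationship.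

Step 9
Reactants: 21 (4R,5R)-4-(1,3-dithian-2-yl)-5-[(1S,2E,6Z)-1-hydroxy-7-iodo-2,6-dimethylhepta-2,6-dien-1-yl]dihydrofuran-2(3H)-one
Product: 22 (1S,2E,6Z)-1-[(2R,3R)-3-(1,3-dithian-2-yl)-5-oxotetrahydrofuran-2-yl]-7-iodo-2,6-dimethylhepta-2,6-dien-1-yl 2-methylpropanoate
Conditions: (i-PrCO)2O, Et3N, DMAP (cat.), CH2Cl2, 0 °C → rt
Reagents that add atoms: isobutyric anhydride, CC(C)C(=O)OC(=O)C(C)C
Why: DMAP-catalysed acylation (nucleophilic catalysis) of the secondary allylic alcohol installs the C9 isobutyrate of the target with no change at C9.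

Step 10
Reactants: 22 (1S,2E,6Z)-1-[(2R,3R)-3-(1,3-dithian-2-yl)-5-oxotetrahydrofuran-2-yl]-7-iodo-2,6-dimethylhepta-2,6-dien-1-yl 2-methylpropanoate
Product: 23 (1S,2E,6Z)-1-[(2R,3R)-3-formyl-5-oxotetrahydrofuran-2-yl]-7-iodo-2,6-dimethylhepta-2,6-dien-1-yl 2-methylpropanoate
Conditions: PhI(OCOCF3)2, NaHCO3, MeCN/H2O (9:1), 0 °C; used at once
Reagents that add atoms: water, O
Why: Oxidative dithioacetal hydrolysis with a hypervalent iodine reagent: sulfur is oxidized, water captures the thionium ion and the aldehyde is released quickly under bicarbonate buffering, so the alkenyl iodide, the alkenes and both esters should survive and C7 should neither epimerize nor lose the β-acyloxy group.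

Step 11
Reactants: 23 (1S,2E,6Z)-1-[(2R,3R)-3-formyl-5-oxotetrahydrofuran-2-yl]-7-iodo-2,6-dimethylhepta-2,6-dien-1-yl 2-methylpropanoate
Product: 25 ten-membered (Z)-allylic alcohol (3aS,4R,5Z,9E,11S,11aR)-4-hydroxy-6,10-dimethyl-2-oxo-2,3,3a,4,7,8,11,11a-octahydrocyclodeca[b]furan-11-yl 2-methylpropanoate, via alkenylchromium 24 (not isolated)
Conditions: CrCl2 (excess), NiCl2 (cat.), degassed DMSO, rt, slow addition of 23 to about 0.003 M; then H2O
Reagents that add atoms: none
Why: Nozaki–Hiyama–Kishi reaction: zerovalent nickel (formed from NiCl2 by divalent chromium) inserts into the C5–I bond, the alkenyl group passes to trivalent chromium with retention of the Z geometry, and alkenylchromium 24 adds to the C6 aldehyde; the closest known reaction type is the chromium/nickel-mediated alkenyl halide–aldehyde macrocyclization. The ten-membered ring closes in a 10-exo-trig mode, helped by the trans-lactone and the two trisubstituted alkenes, which leave few free rotors, and by high dilution, which suppresses intermolecular coupling. The new C6 stereocentre is controlled by the adjacent C7 centre (1,2-induction, Felkin–Anh): C5 should approach anti to the C7–C8 bond and past the C7 hydrogen, which puts the hydroxyl syn to C11 in the C5–C8 zigzag, as the target requires. The step needs chemoselectivity for the aldehyde over the lactone and ester carbonyls, secured by the low nucleophilicity of alkenylchromium reagents, and it needs C7 to keep its configuration, secured by the neutral, non-basic medium. The hindered allylic isobutyrate is not expected to ionize at the low nickel loading.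

Step 12
Reactants: 25 ten-membered (Z)-allylic alcohol
Product: 26 (3aR,4R,5Z,9E,11S,11aR)-6,10-dimethyl-2-oxo-4-[(triethylsilyl)oxy]-2,3,3a,4,7,8,11,11a-octahydrocyclodeca[b]furan-11-yl 2-methylpropanoate
Conditions: Et3SiOTf, 2,6-lutidine, CH2Cl2, −78 °C
Reagents that add atoms: triethylsilyl trifluoromethanesulfonate, CC[Si](CC)(CC)OS(=O)(=O)C(F)(F)F
Why: Silylation with a silyl triflate and a hindered base protects the hindered C6 hydroxyl, so that no C6 alkoxide can attack the lactone carbonyl (translactonization) in the next step.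

Step 13
Reactants: 26 triethylsilyl ether of 25
Product: 28 (3aR,4R,5Z,9E,11S,11aR)-3-[(dimethylamino)methyl]-6,10-dimethyl-2-oxo-4-[(triethylsilyl)oxy]-2,3,3a,4,7,8,11,11a-octahydrocyclodeca[b]furan-11-yl 2-methylpropanoate (C11 epimer not assigned), via lithium enolate 27 (not isolated)
Conditions: LiN(i-Pr)2, THF, −78 °C; CH2=NMe2+ I−, −78 → 0 °C
Reagents that add atoms: N,N-dimethylmethyleneiminium iodide, C=[N+](C)C.[I-]
Why: Mannich reaction of the lactone lithium enolate with the preformed iminium salt: the γ-lactone α-methylene should be deprotonated kinetically in preference to the hindered, less acidic isobutyrate methine, and C-aminomethylation brings in C13.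

Step 14
Reactants: 28 Mannich base
Product: 30 (3aR,4R,5Z,9E,11S,11aR)-6,10-dimethyl-3-methylidene-2-oxo-4-[(triethylsilyl)oxy]-2,3,3a,4,7,8,11,11a-octahydrocyclodeca[b]furan-11-yl 2-methylpropanoate, via trimethylammonium iodide 29 (not isolated)
Conditions: MeI, MeOH, rt; then aq. NaHCO3, CH2Cl2, rt
Reagents that add atoms: none
Why: Quaternization and Hofmann-type (E1cB) elimination: N-methylation turns the amine into a leaving group and mild base removes the acidic C11 proton to give the exocyclic C11=C13 alkene.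

Step 15
Reactants: 30 α-methylene lactone silyl ether
Product: 31 (3aS,4R,5Z,9E,11S,11aR)-4-hydroxy-6,10-dimethyl-3-methylidene-2-oxo-2,3,3a,4,7,8,11,11a-octahydrocyclodeca[b]furan-11-yl 2-methylpropanoate
Conditions: HF·pyridine, pyridine, THF, 0 °C
Reagents that add atoms: none
Why: Fluoride desilylation of the allylic triethylsilyl ether under pyridine buffering should leave the α-methylene lactone and the isobutyrate untouched.

Step 16
Reactants: 31 (Z)-allylic alcohol with the α-methylene lactone
Product: 32 target, (4S,5R,6S,7S,8R,9S)-4,5-epoxy-6-hydroxy-9-(2-methylpropanoyloxy)germacra-1(10)E,11(13)-dien-12,8-olide (CNP0220196.2)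
Conditions: VO(acac)2 (cat.), t-BuOOH (in decane), CH2Cl2, 0 °C → rt
Reagents that add atoms: tert-butyl hydroperoxide, CC(C)(C)OO
Why: Hydroxyl-directed vanadium-catalysed epoxidation: the C6 vanadate ester delivers the peroxide oxygen to the C4=C5 face syn to the hydroxyl in the conformer with C6–H eclipsing the alkene (allylic 1,3-strain with C3), which should give the threo epoxy alcohol (4S,5R), while the remote C1=C10 alkene and the electron-poor methylene lactone are not epoxidized.

Compound list
1 | pent-3-yn-1-ol | CC#CCCO | starting material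
2 | 5-bromopent-2-yne | CC#CCCBr | intermediate
3 | propyne | CC#C | starting material
4 | pent-3-yn-1-ylmagnesium bromide | CC#CCC[Mg]Br | intermediate (not isolated)
5 | pent-3-yn-1-ylcopper | CC#CCC[Cu] | intermediate (not isolated)
6 | (Z)-(2-methylhept-1-en-5-yn-1-yl)copper | CC#CCC/C(C)=C\[Cu] | intermediate (not isolated)
7 | (Z)-1-iodo-2-methylhept-1-en-5-yne | CC#CCC/C(C)=C\I | intermediate
8 | (R)-5-(hydroxymethyl)dihydrofuran-2(3H)-one | O=C1CC[C@H](CO)O1 | starting material
9 | (R)-5-[(tert-butyldiphenylsilyloxy)methyl]dihydrofuran-2(3H)-one | O=C1CC[C@H](CO[Si](c2ccccc2)(c2ccccc2)C(C)(C)C)O1 | intermediate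
10 | lithium enolate of 9 | [Li]OC1=CC[C@H](CO[Si](c2ccccc2)(c2ccccc2)C(C)(C)C)O1 | intermediate (not isolated)
11 | (5R)-5-[(tert-butyldiphenylsilyloxy)methyl]-3-(phenylselanyl)dihydrofuran-2(3H)-one, C3 epimers | O=C1C([Se]c2ccccc2)C[C@H](CO[Si](c2ccccc2)(c2ccccc2)C(C)(C)C)O1 | intermediate (not isolated)
12 | selenoxide of 11 | O=C1C([Se](=O)c2ccccc2)C[C@H](CO[Si](c2ccccc2)(c2ccccc2)C(C)(C)C)O1 | intermediate (not isolated)
13 | (R)-5-[(tert-butyldiphenylsilyloxy)methyl]furan-2(5H)-one | O=C1C=C[C@H](CO[Si](c2ccccc2)(c2ccccc2)C(C)(C)C)O1 | intermediate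
14 | 1,3-dithiane | C1CSCSC1 | starting material
15 | 2-lithio-1,3-dithiane | [Li]C1SCCCS1 | intermediate (not isolated)
16 | (4R,5R)-5-[(tert-butyldiphenylsilyloxy)methyl]-4-(1,3-dithian-2-yl)dihydrofuran-2(3H)-one | O=C1C[C@@H](C2SCCCS2)[C@H](CO[Si](c2ccccc2)(c2ccccc2)C(C)(C)C)O1 | intermediate
17 | (4R,5R)-4-(1,3-dithian-2-yl)-5-(hydroxymethyl)dihydrofuran-2(3H)-one | O=C1C[C@@H](C2SCCCS2)[C@H](CO)O1 | intermediate
18 | (2R,3R)-3-(1,3-dithian-2-yl)-5-oxotetrahydrofuran-2-carbaldehyde | O=C1C[C@@H](C2SCCCS2)[C@H](C=O)O1 | intermediate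
19 | chlorobis(cyclopentadienyl)[(2E,6Z)-7-iodo-6-methylhepta-2,6-dien-2-yl]zirconium (cyclopentadienyl rings drawn σ-bound) | C/C(=C\CC/C(C)=C\I)[Zr](Cl)(C1C=CC=C1)C1C=CC=C1 | intermediate (not isolated)
20 | [(2E,6Z)-7-iodo-6-methylhepta-2,6-dien-2-yl](methyl)zinc | C/C(=C\CC/C(C)=C\I)[Zn]C | intermediate (not isolated)
21 | (4R,5R)-4-(1,3-dithian-2-yl)-5-[(1S,2E,6Z)-1-hydroxy-7-iodo-2,6-dimethylhepta-2,6-dien-1-yl]dihydrofuran-2(3H)-one | O=C1C[C@@H](C2SCCCS2)[C@H]([C@@H](O)/C(C)=C/CC/C(C)=C\I)O1 | intermediate
22 | (1S,2E,6Z)-1-[(2R,3R)-3-(1,3-dithian-2-yl)-5-oxotetrahydrofuran-2-yl]-7-iodo-2,6-dimethylhepta-2,6-dien-1-yl 2-methylpropanoate | O=C1C[C@@H](C2SCCCS2)[C@H]([C@@H](OC(=O)C(C)C)/C(C)=C/CC/C(C)=C\I)O1 | intermediate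
23 | (1S,2E,6Z)-1-[(2R,3R)-3-formyl-5-oxotetrahydrofuran-2-yl]-7-iodo-2,6-dimethylhepta-2,6-dien-1-yl 2-methylpropanoate (cyclization precursor) | O=C1C[C@@H](C=O)[C@H]([C@@H](OC(=O)C(C)C)/C(C)=C/CC/C(C)=C\I)O1 | intermediate
24 | alkenylchromium dichloride derived from 23 (C5–CrCl2) | O=C1C[C@@H](C=O)[C@H]([C@@H](OC(=O)C(C)C)/C(C)=C/CC/C(C)=C\[Cr](Cl)Cl)O1 | intermediate (not isolated)
25 | (3aS,4R,5Z,9E,11S,11aR)-4-hydroxy-6,10-dimethyl-2-oxo-2,3,3a,4,7,8,11,11a-octahydrocyclodeca[b]furan-11-yl 2-methylpropanoate (germacrane locants 6R,7S,8R,9S; 13-nor, 4,5-deoxy target) | C1C(=O)O[C@@H]2[C@@H]1[C@H](O)/C=C(C)\CC/C=C(\C)[C@@H]2OC(=O)C(C)C | intermediate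
26 | (3aR,4R,5Z,9E,11S,11aR)-6,10-dimethyl-2-oxo-4-[(triethylsilyl)oxy]-2,3,3a,4,7,8,11,11a-octahydrocyclodeca[b]furan-11-yl 2-methylpropanoate | C1C(=O)O[C@@H]2[C@@H]1[C@H](O[Si](CC)(CC)CC)/C=C(C)\CC/C=C(\C)[C@@H]2OC(=O)C(C)C | intermediate
27 | lithium enolate of 26 | C1=C(O[Li])O[C@@H]2[C@@H]1[C@H](O[Si](CC)(CC)CC)/C=C(C)\CC/C=C(\C)[C@@H]2OC(=O)C(C)C | intermediate (not isolated)
28 | (3aR,4R,5Z,9E,11S,11aR)-3-[(dimethylamino)methyl]-6,10-dimethyl-2-oxo-4-[(triethylsilyl)oxy]-2,3,3a,4,7,8,11,11a-octahydrocyclodeca[b]furan-11-yl 2-methylpropanoate (C11 epimer not assigned) | CN(C)CC1C(=O)O[C@@H]2[C@@H]1[C@H](O[Si](CC)(CC)CC)/C=C(C)\CC/C=C(\C)[C@@H]2OC(=O)C(C)C | intermediate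
29 | trimethylammonium iodide of 28 | C[N+](C)(C)CC1C(=O)O[C@@H]2[C@@H]1[C@H](O[Si](CC)(CC)CC)/C=C(C)\CC/C=C(\C)[C@@H]2OC(=O)C(C)C.[I-] | intermediate (not isolated)
30 | (3aR,4R,5Z,9E,11S,11aR)-6,10-dimethyl-3-methylidene-2-oxo-4-[(triethylsilyl)oxy]-2,3,3a,4,7,8,11,11a-octahydrocyclodeca[b]furan-11-yl 2-methylpropanoate | C=C1C(=O)O[C@@H]2[C@@H]1[C@H](O[Si](CC)(CC)CC)/C=C(C)\CC/C=C(\C)[C@@H]2OC(=O)C(C)C | intermediate
31 | (3aS,4R,5Z,9E,11S,11aR)-4-hydroxy-6,10-dimethyl-3-methylidene-2-oxo-2,3,3a,4,7,8,11,11a-octahydrocyclodeca[b]furan-11-yl 2-methylpropanoate | C=C1C(=O)O[C@@H]2[C@@H]1[C@H](O)/C=C(C)\CC/C=C(\C)[C@@H]2OC(=O)C(C)C | intermediate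
32 | (4S,5R,6S,7S,8R,9S)-4,5-epoxy-6-hydroxy-9-(2-methylpropanoyloxy)germacra-1(10)E,11(13)-dien-12,8-olide (CNP0220196.2) | C=C1C(=O)O[C@@H]2[C@@H]1[C@H](O)[C@H]1O[C@@]1(C)CC/C=C(\C)[C@@H]2OC(=O)C(C)C | target

Total step count: 16.
Longest linear sequence: 14 steps (8 to 32, steps 3 to 16); the side chain 7 takes 2 further steps (steps 1 and 2) and joins at step 8.

Steps most likely to fail

Step 11. What may go wrong: attack of the alkenylchromium on the other face of the C6 aldehyde, if the macrocyclic constraint overrides Felkin–Anh control, so that C6 is formed with poor facial selectivity. Intermolecular coupling may also compete with ring closure. The fallback sets out from 25 as obtained (mixed with its C6 epimer). The allylic alcohol would be oxidized with 1,1,1-triacetoxy-1,1-dihydro-1,2-benziodoxol-3(1H)-one (NaHCO3, CH2Cl2, 0 °C) to the ten-membered (Z)-enone F2. The ketone would then be reduced under reagent control by CBS reduction with (R)-2-methyl-CBS-oxazaborolidine and catecholborane (toluene, −78 °C), the alkenyl arm acting as the larger ketone substituent. C6 is then set by hydride delivery and no longer by the C–C bond formation, and the sequence comes back to the route at 25.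

Step 8. What may go wrong: poor facial selectivity at the C9 aldehyde, through competition between the polar Felkin–Anh transition state and zinc-chelated or sulfur-coordinated ones, and incomplete regiocontrol of the hydrozirconation. The fallback sets out from 21 as obtained (mixed with its C9 epimer). Parikh–Doering oxidation (SO3·pyridine, DMSO, i-Pr2NEt, CH2Cl2, 0 °C), which tolerates the dithiane, would give the conjugated C9 ketone F1. CBS reduction with (S)-2-methyl-CBS-oxazaborolidine and catecholborane, the α-methylalkenyl group acting as the larger substituent, should deliver 9S and come back to the route at 21.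

Step 16. What may go wrong: oxygen delivery to the wrong face of C4=C5 if the ring conformer holds the hydroxyl over the other alkene face, as is known for medium-ring allylic alcohols, or Lewis-acid-induced transannular opening of the new epoxide. The fallback sets out from 30 and replaces hydroxyl direction by steric control. Epoxidation of the silyl ether with dimethyldioxirane (acetone, −20 °C) should occur anti to the bulky C6 silyloxy group and give the epoxy silyl ether F3. The C1=C10 alkene is the more deactivated one, by its allylic acyloxy group. Desilylation with HF·pyridine/pyridine (THF, 0 °C) then comes back to the route at 32.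

Further compounds
F1 | step 8 | (4R,5R)-4-(1,3-dithian-2-yl)-5-[(2E,6Z)-7-iodo-2,6-dimethylhepta-2,6-dienoyl]dihydrofuran-2(3H)-one | O=C1C[C@@H](C2SCCCS2)[C@H](C(=O)/C(C)=C/CC/C(C)=C\I)O1
F2 | step 11 | (3aR,5Z,9E,11S,11aR)-6,10-dimethyl-2,4-dioxo-2,3,3a,4,7,8,11,11a-octahydrocyclodeca[b]furan-11-yl 2-methylpropanoate | C1C(=O)O[C@@H]2[C@@H]1C(=O)/C=C(C)\CC/C=C(\C)[C@@H]2OC(=O)C(C)C
F3 | step 16 | 6-O-triethylsilyl ether of 32 | C=C1C(=O)O[C@@H]2[C@@H]1[C@H](O[Si](CC)(CC)CC)[C@H]1O[C@@]1(C)CC/C=C(\C)[C@@H]2OC(=O)C(C)C
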